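Both chroman rings are traced back, through their chromenes, to an open dimer by cutting C4–C4a and O1–C2 in each. In ring A and ring B alike, O1 sits on C8a, whose neighbours are the acyl-bearing C8 and C4a. A 1,1-dimethylpropargyl ether on that oxygen therefore has only one free ortho carbon. The bis-ether precursor already holds the (R)-methine, and each ring carries one benzyl ether (later 5-OH) and one chelated hydroxyl (7-OH). Heating drives both ethers through [3,3] shift, hydrogen shift and oxa-6π closure. Two pyran rings and four bonds form in one neutral operation. Hydrogenation then gives the target.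

Key step: step 9

Configuration check: the SMILES gives R at C2 of the 2-methylbutanoyl group and R at the methine. Ring A outranks ring B only through the ethyl branch of its acyl group, so the descriptor stays R from the open dimer to the target.

Catalyst choice: the sense of induction in step 8 cannot be read from the structure. The squaramide, made from 9-amino-9-deoxy-epi-quinine or 9-amino-9-deoxy-epi-quinidine and 3,5-bis(trifluoromethyl)aniline, is defined as the pseudo-enantiomer found to give the (R)-methine.

Design remark: the hydroxyl next to the methine stays free on each ring. It is needed to form and to accept the o-quinone methide, its hydrogen bond to the ketone holds the proton during heating, and capping it would expose the assembled dimer to strong base.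

Step 1
Reactants: 1 phloroglucinol; 2 (R)-2-methylbutanoic acid
Product: 4 (R)-2-methyl-1-(2,4,6-trihydroxyphenyl)butan-1-one, via (R)-2-methylbutanoyl chloride 3 (not isolated)
Conditions: 2, (COCl)2, cat. DMF, CH2Cl2, 0 °C to rt, evaporate; then 1, AlCl3, CH2Cl2/MeNO2, 0 to 40 °C; cold 1 M HCl
Reagents that add atoms: none
Why: Friedel–Crafts C-acylation of the symmetrical, threefold-activated arene can give only one mono-ketone, the first acyl group deactivates the ring against a second, and base-free chloride formation with a temperature ceiling of 40 °C avoids ketene and enol pathways, so the (R)-centre brought in by 2 is kept.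

Step 2
Reactants: 4 (R)-2-methyl-1-(2,4,6-trihydroxyphenyl)butan-1-one
Product: 5 (R)-1-[4-(benzyloxy)-2,6-dihydroxyphenyl]-2-methylbutan-1-one
Conditions: BnBr (1.0 equiv), K2CO3 (1.1 equiv), DMF, 0 °C to rt
Reagents that add atoms: benzyl bromide, BrCc1ccccc1
Why: Williamson etherification with one equivalent of halide and a weak base goes to the 4-hydroxyl, which is the most acidic (para to the ketone) and the least hindered, while phenolate formation lowers the acidity of the ketone α-hydrogen and so protects the (R)-centre.

Step 3
Reactants: 5 (R)-1-[4-(benzyloxy)-2,6-dihydroxyphenyl]-2-methylbutan-1-one; 6 3-chloro-3-methylbut-1-yne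
Product: 7 ring A monomer, (R)-1-{4-(benzyloxy)-2-hydroxy-6-[(2-methylbut-3-yn-2-yl)oxy]phenyl}-2-methylbutan-1-one
Conditions: 6 (1.2 equiv), DBU (1.3 equiv), CuCl2·2H2O (1 mol%), MeCN, Ar, 0 °C
Reagents that add atoms: none
Why: Copper-catalysed O-propargylation of a phenol by a tertiary propargylic chloride (through a copper acetylide that ionises) runs at 0 °C, far below the onset of the Claisen shift, and stops at the mono-ether because the two hydroxyls of 5 are equivalent and the one left over is tied into the hydrogen bond to the ketone.

Step 4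
Reactants: 1 phloroglucinol; 8 isobutyryl chloride
Product: 9 2-methyl-1-(2,4,6-trihydroxyphenyl)propan-1-one
Conditions: AlCl3, CH2Cl2/MeNO2, 0 to 40 °C; cold 1 M HCl
Reagents that add atoms: none
Why: Friedel–Crafts C-acylation of the symmetrical arene gives a single mono-ketone, since the acyl group introduced first deactivates the ring.

Step 5
Reactants: 9 2-methyl-1-(2,4,6-trihydroxyphenyl)propan-1-one
Product: 10 1-[4-(benzyloxy)-2,6-dihydroxyphenyl]-2-methylpropan-1-one
Conditions: BnBr (1.0 equiv), K2CO3 (1.1 equiv), DMF, 0 °C to rt
Reagents that add atoms: benzyl bromide, BrCc1ccccc1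
Why: Williamson etherification picks the para hydroxyl for the same reasons of acidity and access as in step 2.

Step 6
Reactants: 10 1-[4-(benzyloxy)-2,6-dihydroxyphenyl]-2-methylpropan-1-one; 6 3-chloro-3-methylbut-1-yne
Product: 11 ring B monomer, 1-{4-(benzyloxy)-2-hydroxy-6-[(2-methylbut-3-yn-2-yl)oxy]phenyl}-2-methylpropan-1-one
Conditions: 6 (1.2 equiv), DBU (1.3 equiv), CuCl2·2H2O (1 mol%), MeCN, Ar, 0 °C
Reagents that add atoms: none
Why: Copper-catalysed O-propargylation as in step 3 etherifies one of two equivalent hydroxyls and leaves the chelated one untouched.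

Step 7
Reactants: 11 ring B monomer; 12 6-methylheptanal
Product: 13 racemic ring B sulfone, 1-{4-(benzyloxy)-2-hydroxy-3-[6-methyl-1-(4-methylbenzenesulfonyl)heptyl]-6-[(2-methylbut-3-yn-2-yl)oxy]phenyl}-2-methylpropan-1-one
Conditions: 12 (1.5 equiv), p-TolSO2H (1.5 equiv, freshly liberated from its sodium salt), 4 Å MS, CH2Cl2, rt
Reagents that add atoms: p-toluenesulfinic acid, Cc1ccc(cc1)S(=O)O
Why: Three-component sulfonylalkylation (Friedel–Crafts hydroxyalkylation, loss of water, capture by sulfinate, as known for indoles, naphthols and electron-rich phenols) should occur at C3 between the free hydroxyl and the benzyl ether, because C5 is shielded by the tertiary ether, and the racemic centre it creates is erased in step 8.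

Step 8
Reactants: 13 racemic ring B sulfone; 7 ring A monomer
Product: 15 open (R)-methine dimer (per ring one benzyl ether plus one 1,1-dimethylpropargyl ether plus one free hydroxyl), via ring B o-quinone methide 14 (not isolated)
Conditions: 7 (1.5 equiv), quinine- or quinidine-derived 3,5-bis(trifluoromethyl)phenyl squaramide (10 mol%) of the pseudo-enantiomeric series that gives the (R)-methine, 5% aq. NaHCO3, toluene, 0 °C to rt
Reagents that add atoms: none
Why: Base-induced 1,4-elimination of sulfinate, which the water layer carries away, gives planar 14, and the asymmetric Friedel–Crafts-type conjugate addition to it under bifunctional amine–squaramide catalysis sets the methine, the squaramide N–H pair binding the ring-carbonyl/acyl-carbonyl pair of 14 and the quinuclidine holding the phenol of 7 so that C3 of 7 (ortho to its hydroxyl and the less hindered free carbon) adds to one face before rearomatisation of both rings makes the bond permanent.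

Step 9
Reactants: 15 open (R)-methine dimer
Product: 18 bis-chromene bis(benzyl ether), via bis(allenylphenol) 16 (not isolated), via bis(vinyl o-quinone methide) 17 (not isolated)
Conditions: o-xylene (0.02 M, degassed), BHT (cat.), base-washed sealed tube, 140 °C
Reagents that add atoms: none
Why: Each aryl 1,1-dimethylpropargyl ether undergoes an aromatic propargyl Claisen [3,3] shift to its only hydrogen-bearing ortho carbon (the future C4a; a shift to the acyl-bearing C8 is unproductive and reversible), and enolisation gives the allenylphenols 16. A 1,5-hydrogen shift from the newly freed hydroxyl to the central allene carbon then gives the vinyl o-quinone methides 17. Each pyran ring closes by a thermal disrotatory oxa-6π electrocyclisation in which the carbonyl oxygen, the same atom that carried the propargyl group, bonds to the C(CH3)2 terminus and the arene is restored. The closest known reaction type is the thermal conversion of aryl 1,1-dimethylpropargyl ethers into 2,2-dimethyl-2H-chromenes, also known for arenes bearing two such ethers, and here it runs once on each of two electronically independent rings. No stereocentre is created, and the (R)-methine and the (R)-acyl centre are spectators because no acid, base or metal is present and the hydroxyls beside the methine are locked in hydrogen bonds to their ketones. The selectivity needed is regiochemical (which ortho carbon, which oxygen) and is secured by the acyl group on C8, by the benzyl group masking the only other oxygen next to C4a, and by the gem-dimethyl group, which accelerates the shift enough for 140 °C to suffice.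

Step 10
Reactants: 18 bis-chromene bis(benzyl ether)
Product: 19 target CNP0287681.1
Conditions: H2 (1 atm), 10% Pd/C, EtOAc/EtOH, rt
Reagents that add atoms: none
Why: Heterogeneous catalytic hydrogenation saturates both styrene-type C3=C4 bonds and hydrogenolysis removes both benzyl ethers in the same operation, while the hydrogen-bonded aryl ketones, the aryl–methine bonds and both stereocentres are inert under these neutral conditions.

Compound list
1 | phloroglucinol | Oc1cc(O)cc(O)c1 | starting material
2 | (R)-2-methylbutanoic acid | CC[C@@H](C)C(=O)O | starting material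
3 | (R)-2-methylbutanoyl chloride | CC[C@@H](C)C(=O)Cl | intermediate
4 | (R)-2-methyl-1-(2,4,6-trihydroxyphenyl)butan-1-one | CC[C@@H](C)C(=O)c1c(O)cc(O)cc1O | intermediate
5 | (R)-1-[4-(benzyloxy)-2,6-dihydroxyphenyl]-2-methylbutan-1-one | CC[C@@H](C)C(=O)c1c(O)cc(OCc2ccccc2)cc1O | intermediate
6 | 3-chloro-3-methylbut-1-yne | CC(C)(Cl)C#C | starting material
7 | (R)-1-{4-(benzyloxy)-2-hydroxy-6-[(2-methylbut-3-yn-2-yl)oxy]phenyl}-2-methylbutan-1-one (ring A monomer) | CC[C@@H](C)C(=O)c1c(O)cc(OCc2ccccc2)cc1OC(C)(C)C#C | intermediate
8 | isobutyryl chloride | CC(C)C(=O)Cl | starting material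
9 | 2-methyl-1-(2,4,6-trihydroxyphenyl)propan-1-one | CC(C)C(=O)c1c(O)cc(O)cc1O | intermediate
10 | 1-[4-(benzyloxy)-2,6-dihydroxyphenyl]-2-methylpropan-1-one | CC(C)C(=O)c1c(O)cc(OCc2ccccc2)cc1O | intermediate
11 | 1-{4-(benzyloxy)-2-hydroxy-6-[(2-methylbut-3-yn-2-yl)oxy]phenyl}-2-methylpropan-1-one (ring B monomer) | CC(C)C(=O)c1c(O)cc(OCc2ccccc2)cc1OC(C)(C)C#C | intermediate
12 | 6-methylheptanal | CC(C)CCCCC=O | starting material
13 | 1-{4-(benzyloxy)-2-hydroxy-3-[6-methyl-1-(4-methylbenzenesulfonyl)heptyl]-6-[(2-methylbut-3-yn-2-yl)oxy]phenyl}-2-methylpropan-1-one, racemic | CC(C)CCCCC(c1c(O)c(C(=O)C(C)C)c(OC(C)(C)C#C)cc1OCc2ccccc2)S(=O)(=O)c3ccc(C)cc3 | intermediate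
14 | 5-(benzyloxy)-6-(6-methylheptylidene)-3-[(2-methylbut-3-yn-2-yl)oxy]-2-(2-methylpropanoyl)cyclohexa-2,4-dien-1-one, alkylidene geometry not defined | O=C1C(=CCCCCC(C)C)C(OCc2ccccc2)=CC(OC(C)(C)C#C)=C1C(=O)C(C)C | intermediate
15 | (2R)-1-{4-(benzyloxy)-3-[(1R)-1-{6-(benzyloxy)-2-hydroxy-4-[(2-methylbut-3-yn-2-yl)oxy]-3-(2-methylpropanoyl)phenyl}-6-methylheptyl]-2-hydroxy-6-[(2-methylbut-3-yn-2-yl)oxy]phenyl}-2-methylbutan-1-one (open dimer, key-step precursor) | CC[C@@H](C)C(=O)c1c(O)c([C@H](CCCCC(C)C)c2c(OCc3ccccc3)cc(OC(C)(C)C#C)c(C(=O)C(C)C)c2O)c(OCc2ccccc2)cc1OC(C)(C)C#C | intermediate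
16 | bis(allenylphenol): 15 in which each propargyl ether oxygen has become OH and the adjacent ring carbon carries CH=C=C(CH3)2; (R)-methine, (R)-acyl centre | CC[C@@H](C)C(=O)c1c(O)c([C@H](CCCCC(C)C)c2c(OCc3ccccc3)c(C=C=C(C)C)c(O)c(C(=O)C(C)C)c2O)c(OCc2ccccc2)c(C=C=C(C)C)c1O | intermediate
17 | bis(vinyl o-quinone methide): each ring a 6-(3-methylbut-2-enylidene)cyclohexa-2,4-dien-1-one; (R)-methine, (R)-acyl centre | CC[C@@H](C)C(=O)C1=C(O)C([C@H](CCCCC(C)C)C2=C(OCc3ccccc3)C(=CC=C(C)C)C(=O)C(C(=O)C(C)C)=C2O)=C(OCc2ccccc2)C(=CC=C(C)C)C1=O | intermediate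
18 | (2R)-1-{5-(benzyloxy)-6-[(1R)-1-[5-(benzyloxy)-7-hydroxy-2,2-dimethyl-8-(2-methylpropanoyl)-2H-chromen-6-yl]-6-methylheptyl]-7-hydroxy-2,2-dimethyl-2H-chromen-8-yl}-2-methylbutan-1-one (key-step product) | CC[C@@H](C)C(=O)c1c(O)c([C@H](CCCCC(C)C)c2c(OCc3ccccc3)c3c(c(C(=O)C(C)C)c2O)OC(C)(C)C=C3)c(OCc2ccccc2)c2c1OC(C)(C)C=C2 | intermediate
19 | (2R)-1-{6-[(1R)-1-[5,7-dihydroxy-2,2-dimethyl-8-(2-methylpropanoyl)-3,4-dihydro-2H-chromen-6-yl]-6-methylheptyl]-5,7-dihydroxy-2,2-dimethyl-3,4-dihydro-2H-chromen-8-yl}-2-methylbutan-1-one | CC[C@@H](C)C(=O)c1c(O)c([C@H](CCCCC(C)C)c2c(O)c3c(c(C(=O)C(C)C)c2O)OC(C)(C)CC3)c(O)c2c1OC(C)(C)CC2 | target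

Total step count: 10. Longest linear sequence: 7 (steps 4, 5, 6, 7, 8, 9, 10, from phloroglucinol through ring B).

Steps most likely to fail

Step 8. Facial selectivity at the methide carbon may be poor. That carbon lies between a carbonyl and a benzyl ether, so both alkylidene geometries can be populated, and the chelated phenol of the nucleophile may bind the catalyst only weakly. Attack through C5 of the nucleophile, or drift of the methide to an alkenylphenol by hydrogen shift, would lower the throughput. The fallback replaces catalysis by separation. It sets out from 13 and 7 and runs the elimination–addition with an achiral base (5% aq. NaHCO3, cat. DABCO, toluene, rt). This should give 15 together with its (1S)-methine epimer F1. The (R)-acyl centre makes the two compounds diastereomers, so they are separated by preparative supercritical-fluid chromatography on an amylose carbamate phase. The route is rejoined at 15.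

Step 9. An aryl–methine bond may reopen thermally during prolonged heating, with loss of configuration or exchange of rings. The two rings may also rearrange at very different rates, so that half-closed material decays. The fallback moves the pericyclic closure in front of the coupling. It sets out from 7 and 11, and each monomer is heated alone (o-xylene, 140 °C) to give ring A chromene F2 and ring B chromene F3. F3 with 12 and p-TolSO2H gives chromene sulfone F4. Under the conditions of step 8, F4 eliminates to chromene o-quinone methide F5, and F2, which now has a single free aromatic carbon, adds to it. The product is 18, where the route is rejoined.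

Step 7. Over-condensation is the main danger: the methide formed under acid may be captured by a second molecule of 11 rather than by sulfinate. The ketone-deactivated ring may also react sluggishly with an enolisable aldehyde. The fallback separates C–C bond formation from sulfinate introduction. It sets out from 11, and EtMgBr (1.0 equiv, CH2Cl2/toluene, 0 °C) deprotonates only the phenol. The bromomagnesium phenolate coordinates 12 and delivers it to the ortho carbon (metal-phenolate-directed ortho-hydroxyalkylation) to give o-hydroxybenzyl alcohol F6. Brief treatment of F6 with p-TolSO2H in CH2Cl2 exchanges hydroxyl for sulfinate. The route is rejoined at 13.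

Further compounds
F1 | step 8 | (1S)-methine epimer of 15 | CC[C@@H](C)C(=O)c1c(O)c([C@@H](CCCCC(C)C)c2c(OCc3ccccc3)cc(OC(C)(C)C#C)c(C(=O)C(C)C)c2O)c(OCc2ccccc2)cc1OC(C)(C)C#C
F2 | step 9 | ring A chromene, (2R)-1-[5-(benzyloxy)-7-hydroxy-2,2-dimethyl-2H-chromen-8-yl]-2-methylbutan-1-one | CC[C@@H](C)C(=O)c1c(O)cc(OCc2ccccc2)c2c1OC(C)(C)C=C2
F3 | step 9 | ring B chromene, 1-[5-(benzyloxy)-7-hydroxy-2,2-dimethyl-2H-chromen-8-yl]-2-methylpropan-1-one | CC(C)C(=O)c1c(O)cc(OCc2ccccc2)c2c1OC(C)(C)C=C2
F4 | step 9 | chromene sulfone, 1-{5-(benzyloxy)-7-hydroxy-2,2-dimethyl-6-[6-methyl-1-(4-methylbenzenesulfonyl)heptyl]-2H-chromen-8-yl}-2-methylpropan-1-one, racemic | CC(C)CCCCC(c1c(O)c(C(=O)C(C)C)c2OC(C)(C)C=Cc2c1OCc3ccccc3)S(=O)(=O)c4ccc(C)cc4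
F5 | step 9 | chromene o-quinone methide, 5-(benzyloxy)-2,2-dimethyl-6-(6-methylheptylidene)-8-(2-methylpropanoyl)-2H-chromen-7(6H)-one | O=C1C(=CCCCCC(C)C)C(OCc2ccccc2)=C2C=CC(C)(C)OC2=C1C(=O)C(C)C
F6 | step 7 | o-hydroxybenzyl alcohol, 1-{4-(benzyloxy)-2-hydroxy-3-(1-hydroxy-6-methylheptyl)-6-[(2-methylbut-3-yn-2-yl)oxy]phenyl}-2-methylpropan-1-one, racemic | CC(C)CCCCC(O)c1c(O)c(C(=O)C(C)C)c(OC(C)(C)C#C)cc1OCc2ccccc2
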